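**Plan**

- Retrosynthesis: the aryl ester C(=O)–O bond between ring A and the central 3-hydroxybutanoate is cut first. Within that unit the butanoate C1–C2 bond and the C1–O ester bond to the ring C side chain are cut together (epoxide, CO, alcohol), then the aryl–CH2 bond of ring C. In the ring A acid the aryl–CO2H bond and the two C–C bonds at the ketone carbon (held as a 1,3-dithiane) are cut.
- Forward: no ring is formed. The chain is joined from ring C towards ring A: alcohol 4, carbonylative esterification to 8, acylation by acid 19, dithiane hydrolysis, hydrogenolysis.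
- Enabling feature: the three stereocentres are C2 of the propan-2-yl chain on the 3,5-dihydroxyphenyl ring C, C3 of the butanoate, and C4 of the 2-oxopentyl chain on ring A. Each is an (R)-CH(CH3)–O carbon with a CH2 neighbour, that is C2 of (R)-propylene oxide after opening at CH2 by the ring C aryl, by CO (the new butanoate C1) or by an acyl anion equivalent.
- Stereochemistry: all three centres come from (R)-propylene oxide 2. Its C2–O bond is never broken, so no centre is created or inverted.

Key step: step 2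

Remark: compounds 1, 2, 5, 9 and 12 are taken as commercial, 2 as the single (R) enantiomer; the target SMILES defines all three centres as R.

**Route**

Step 1
Reactants: 1 1,3-bis(benzyloxy)-5-bromobenzene; 2 (R)-propylene oxide
Product: 4 (R)-1-[3,5-bis(benzyloxy)phenyl]propan-2-ol, via [3,5-bis(benzyloxy)phenyl]magnesium bromide 3 (not isolated)
Conditions: Mg, cat. I2, THF, reflux; then CuI (10 mol%), 2, THF, −30 to 0 °C; 1 M HCl work-up
Reagents that add atoms: none
Why: Copper-catalysed ring opening of a terminal epoxide by an aryl Grignard reagent is an SN2 attack at the CH2 terminus, so the C2–O bond and the (R) configuration of 2 pass unchanged into 4.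

Step 2
Reactants: 4 (R)-1-[3,5-bis(benzyloxy)phenyl]propan-2-ol; 2 (R)-propylene oxide; 5 carbon monoxide
Product: 8 (R)-1-[3,5-bis(benzyloxy)phenyl]propan-2-yl (R)-3-hydroxybutanoate, via (R)-2-hydroxypropylcobalt tetracarbonyl 6 (not isolated), via (R)-3-hydroxybutanoylcobalt tetracarbonyl 7 (not isolated)
Conditions: Co2(CO)8 (5 mol%), 3-hydroxypyridine (10 mol%), CO (40 bar), THF (concentrated), 60 °C; 4 in threefold excess over 2, surplus 4 recovered
Reagents that add atoms: none
Why: Proposed new method: 3-hydroxypyridine should convert Co2(CO)8 into a pyridinium tetracarbonylcobaltate pair (equivalent to HCo(CO)4), whose acidic partner activates the oxirane oxygen of 2 while the [Co(CO)4]− anion opens it by SN2 attack at the unsubstituted CH2 to give alkylcobalt 6; CO insertion gives acylcobalt 7, which the hydroxyl of 4 cleaves to ester 8 with return of HCo(CO)4. The closest known reaction type is the Co2(CO)8/3-hydroxypyridine methoxycarbonylation of terminal epoxides to β-hydroxy methyl esters, extended here from methanol as cosolvent to a secondary alcohol in modest excess. No ring closes, and two skeletal bonds form, the butanoate C1–C2 bond and the C1–O ester bond. No stereocentre is created, because the C2–O bond of the epoxide and the carbinol C–O bond of 4 are never broken, so (R)-2 and (R)-4 are carried into (R,R)-8 with retention. The step needs attack at CH2 and not at CH, which the methyl group secures sterically, and capture of 7 by 4 in preference to the hydroxyl of 8 (chain growth) or to lactone and oligo(3-hydroxybutanoate) formation, which the excess and high concentration of 4 and the weaker, internally hydrogen-bonded hydroxyl of 8 should secure. CO pressure and the moderate temperature should hold back isomerisation of 2 to acetone.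

Step 3
Reactants: 9 [3,5-bis(benzyloxy)phenyl]methanol
Product: 10 [3,5-bis(benzyloxy)-2-bromophenyl]methanol
Conditions: NBS (1.0 equiv), CH2Cl2, 0 °C
Reagents that add atoms: N-bromosuccinimide, O=C1CCC(=O)N1Br
Why: Electrophilic aromatic bromination of a 3,5-dialkoxybenzyl alcohol goes to the position next to the CH2OH group (para to one ether, ortho to the other), the site between the two ethers being the more hindered.

Step 4
Reactants: 10 [3,5-bis(benzyloxy)-2-bromophenyl]methanol
Product: 11 1,5-bis(benzyloxy)-2-bromo-3-(bromomethyl)benzene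
Conditions: PBr3, CH2Cl2, 0 °C
Reagents that add atoms: phosphorus tribromide, BrP(Br)Br
Why: Conversion of a primary benzylic alcohol into its bromide with PBr3 (SN2 displacement of the phosphite ester by bromide) is routine and leaves the aryl bromide and the benzyl ethers untouched.

Step 5
Reactants: 12 1,3-dithiane; 2 (R)-propylene oxide
Product: 14 (R)-1-(1,3-dithian-2-yl)propan-2-ol, via 2-lithio-1,3-dithiane 13 (not isolated)
Conditions: n-BuLi, THF, −30 °C; then 2, −30 to 0 °C; H2O quench
Reagents that add atoms: none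
Why: Corey–Seebach umpolung, in which the lithiated dithiane opens the terminal epoxide by SN2 attack at CH2, so the carbinol centre keeps the (R) configuration of 2.

Step 6
Reactants: 14 (R)-1-(1,3-dithian-2-yl)propan-2-ol
Product: 15 2-[(R)-2-(benzyloxy)propyl]-1,3-dithiane
Conditions: NaH, BnBr, cat. n-Bu4NI, THF/DMF, 0 °C to rt
Reagents that add atoms: benzyl bromide, BrCc1ccccc1
Why: Williamson etherification of the sodium alkoxide gives a benzyl ether that withstands the organolithium steps and falls in the final hydrogenolysis together with the aryl benzyl ethers.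

Step 7
Reactants: 15 2-[(R)-2-(benzyloxy)propyl]-1,3-dithiane; 11 1,5-bis(benzyloxy)-2-bromo-3-(bromomethyl)benzene
Product: 17 2-{[3,5-bis(benzyloxy)-2-bromophenyl]methyl}-2-[(R)-2-(benzyloxy)propyl]-1,3-dithiane, via 2-lithio-2-[(R)-2-(benzyloxy)propyl]-1,3-dithiane 16 (not isolated)
Conditions: t-BuLi, THF/HMPA (10:1), −78 °C; then 11, −78 to −40 °C
Reagents that add atoms: none
Why: Second Corey–Seebach alkylation, in which the tertiary dithiane anion displaces the benzylic bromide by SN2 while the aryl bromide, which does not exchange with so stabilised an anion, stays in place.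

Step 8
Reactants: 17 2-{[3,5-bis(benzyloxy)-2-bromophenyl]methyl}-2-[(R)-2-(benzyloxy)propyl]-1,3-dithiane
Product: 19 2,4-bis(benzyloxy)-6-({2-[(R)-2-(benzyloxy)propyl]-1,3-dithian-2-yl}methyl)benzoic acid, via aryllithium 18 (not isolated)
Conditions: n-BuLi, THF, −78 °C; CO2, −78 °C to rt; 1 M HCl
Reagents that add atoms: carbon dioxide, O=C=O
Why: Bromine–lithium exchange at −78 °C outruns deprotonation of the benzyl ethers and attack on the fully substituted dithiane, and carboxylation of the aryllithium with CO2 gives the benzoic acid without any oxidant that could touch sulfur.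

Step 9
Reactants: 19 2,4-bis(benzyloxy)-6-({2-[(R)-2-(benzyloxy)propyl]-1,3-dithian-2-yl}methyl)benzoic acid; 8 (R)-1-[3,5-bis(benzyloxy)phenyl]propan-2-yl (R)-3-hydroxybutanoate
Product: 21 (R)-4-{[(R)-1-[3,5-bis(benzyloxy)phenyl]propan-2-yl]oxy}-4-oxobutan-2-yl 2,4-bis(benzyloxy)-6-({2-[(R)-2-(benzyloxy)propyl]-1,3-dithian-2-yl}methyl)benzoate, via acid chloride 20 (not isolated)
Conditions: 1-chloro-N,N,2-trimethylprop-1-en-1-amine, CH2Cl2, 0 °C to rt; then 8, Et3N, DMAP, CH2Cl2, rt
Reagents that add atoms: none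
Why: DMAP-catalysed acylation of a secondary alcohol by an acid chloride, with the chloride made under neutral conditions by the chloroenamine and the ketone masked so that it cannot lactonise onto the activated carboxyl; the carbinol C–O bond of 8 is not broken, so its configuration is retained.

Step 10
Reactants: 21 the dithiane triester from step 9
Product: 22 (R)-4-{[(R)-1-[3,5-bis(benzyloxy)phenyl]propan-2-yl]oxy}-4-oxobutan-2-yl 2,4-bis(benzyloxy)-6-[(R)-4-(benzyloxy)-2-oxopentyl]benzoate
Conditions: MeI (excess), CaCO3, MeCN/H2O (9:1), 45 °C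
Reagents that add atoms: water, O
Why: Alkylative hydrolysis of a dithiane (S-methylation to the sulfonium salt, then attack of water) under CaCO3 buffering should unmask the ketone without touching the esters, the benzyl ethers or the electron-rich rings that an oxidative reagent could attack.

Step 11
Reactants: 22 the keto triester from step 10
Product: 23 Hansforester K, (R)-4-{[(R)-1-(3,5-dihydroxyphenyl)propan-2-yl]oxy}-4-oxobutan-2-yl 2,4-dihydroxy-6-[(R)-4-hydroxy-2-oxopentyl]benzoate
Conditions: H2 (1 atm), 10% Pd/C, EtOAc/EtOH, rt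
Reagents that add atoms: none
Why: Catalytic hydrogenolysis of the four aryl benzyl ethers and the one alkyl benzyl ether under neutral conditions should free all five hydroxyl groups while the esters, the aliphatic ketone and the three stereocentres stay untouched.

**Compound list**

1 | 1,3-bis(benzyloxy)-5-bromobenzene | Brc1cc(OCc2ccccc2)cc(OCc2ccccc2)c1 | starting material
2 | (R)-propylene oxide, (R)-2-methyloxirane | C[C@@H]1CO1 | starting material
3 | [3,5-bis(benzyloxy)phenyl]magnesium bromide | Br[Mg]c1cc(OCc2ccccc2)cc(OCc2ccccc2)c1 | intermediate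
4 | (R)-1-[3,5-bis(benzyloxy)phenyl]propan-2-ol | C[C@H](Cc1cc(OCc2ccccc2)cc(OCc2ccccc2)c1)O | intermediate
5 | carbon monoxide | [C-]#[O+] | starting material
6 | (R)-2-hydroxypropylcobalt tetracarbonyl | C[C@@H](O)C[Co](=C=O)(=C=O)(=C=O)=C=O | intermediate
7 | (R)-3-hydroxybutanoylcobalt tetracarbonyl | C[C@@H](O)CC(=O)[Co](=C=O)(=C=O)(=C=O)=C=O | intermediate
8 | (R)-1-[3,5-bis(benzyloxy)phenyl]propan-2-yl (R)-3-hydroxybutanoate | C[C@H](Cc1cc(OCc2ccccc2)cc(OCc2ccccc2)c1)OC(=O)C[C@@H](C)O | intermediate
9 | [3,5-bis(benzyloxy)phenyl]methanol | OCc1cc(OCc2ccccc2)cc(OCc2ccccc2)c1 | starting material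
10 | [3,5-bis(benzyloxy)-2-bromophenyl]methanol | OCc1cc(OCc2ccccc2)cc(OCc2ccccc2)c1Br | intermediate
11 | 1,5-bis(benzyloxy)-2-bromo-3-(bromomethyl)benzene | BrCc1cc(OCc2ccccc2)cc(OCc2ccccc2)c1Br | intermediate
12 | 1,3-dithiane | C1CSCSC1 | starting material
13 | 2-lithio-1,3-dithiane | [Li]C1SCCCS1 | intermediate
14 | (R)-1-(1,3-dithian-2-yl)propan-2-ol | C[C@@H](O)CC1SCCCS1 | intermediate
15 | 2-[(R)-2-(benzyloxy)propyl]-1,3-dithiane | C[C@@H](OCc1ccccc1)CC1SCCCS1 | intermediate
16 | 2-lithio-2-[(R)-2-(benzyloxy)propyl]-1,3-dithiane | C[C@@H](OCc1ccccc1)CC1([Li])SCCCS1 | intermediate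
17 | 2-{[3,5-bis(benzyloxy)-2-bromophenyl]methyl}-2-[(R)-2-(benzyloxy)propyl]-1,3-dithiane | C[C@@H](OCc1ccccc1)CC1(Cc2cc(OCc3ccccc3)cc(OCc3ccccc3)c2Br)SCCCS1 | intermediate
18 | {2,4-bis(benzyloxy)-6-({2-[(R)-2-(benzyloxy)propyl]-1,3-dithian-2-yl}methyl)phenyl}lithium | C[C@@H](OCc1ccccc1)CC1(Cc2cc(OCc3ccccc3)cc(OCc3ccccc3)c2[Li])SCCCS1 | intermediate
19 | 2,4-bis(benzyloxy)-6-({2-[(R)-2-(benzyloxy)propyl]-1,3-dithian-2-yl}methyl)benzoic acid | C[C@@H](OCc1ccccc1)CC1(Cc2cc(OCc3ccccc3)cc(OCc3ccccc3)c2C(=O)O)SCCCS1 | intermediate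
20 | 2,4-bis(benzyloxy)-6-({2-[(R)-2-(benzyloxy)propyl]-1,3-dithian-2-yl}methyl)benzoyl chloride | C[C@@H](OCc1ccccc1)CC1(Cc2cc(OCc3ccccc3)cc(OCc3ccccc3)c2C(Cl)=O)SCCCS1 | intermediate
21 | (R)-4-{[(R)-1-[3,5-bis(benzyloxy)phenyl]propan-2-yl]oxy}-4-oxobutan-2-yl 2,4-bis(benzyloxy)-6-({2-[(R)-2-(benzyloxy)propyl]-1,3-dithian-2-yl}methyl)benzoate | C[C@H](Cc1cc(OCc2ccccc2)cc(OCc2ccccc2)c1)OC(=O)C[C@@H](C)OC(=O)c1c(OCc2ccccc2)cc(OCc2ccccc2)cc1CC1(C[C@@H](C)OCc2ccccc2)SCCCS1 | intermediate
22 | (R)-4-{[(R)-1-[3,5-bis(benzyloxy)phenyl]propan-2-yl]oxy}-4-oxobutan-2-yl 2,4-bis(benzyloxy)-6-[(R)-4-(benzyloxy)-2-oxopentyl]benzoate | C[C@H](Cc1cc(OCc2ccccc2)cc(OCc2ccccc2)c1)OC(=O)C[C@@H](C)OC(=O)c1c(OCc2ccccc2)cc(OCc2ccccc2)cc1CC(=O)C[C@@H](C)OCc1ccccc1 | intermediate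
23 | Hansforester K | C[C@H](Cc1cc(O)cc(O)c1)OC(=O)C[C@@H](C)OC(=O)c1c(O)cc(O)cc1CC(=O)C[C@@H](C)O | target

**Count and risks**

Total step count: 11. Longest linear sequence: 7 steps (steps 5, 6, 7, 8, 9, 10, 11; the branch through steps 3 and 4 is equally long).

Steps most likely to fail:

1. Step 2. The acylcobalt may be captured by the hydroxyl of the product instead of by 4, so that the chain grows to oligoesters. Alcoholysis by a secondary alcohol may also be slow enough for cyclisation to the β-lactone and its polymerisation to take over. The fallback uses known chemistry, sets out from 2, 5 and 4 and returns at 8. Methoxycarbonylation of 2 with 5 in MeOH/THF under Co2(CO)8 and 3-hydroxypyridine, the established form of the reaction, gives methyl (R)-3-hydroxybutanoate F1. Silylation (TBSCl, imidazole, DMF) gives methyl (R)-3-[(tert-butyldimethylsilyl)oxy]butanoate F2, and saponification (LiOH, THF/H2O) gives (R)-3-[(tert-butyldimethylsilyl)oxy]butanoic acid F3. Steglich esterification with 4 (DCC, DMAP, CH2Cl2) gives (R)-1-[3,5-bis(benzyloxy)phenyl]propan-2-yl (R)-3-[(tert-butyldimethylsilyl)oxy]butanoate F4, and HF·pyridine in THF frees the hydroxyl to give 8.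

2. Step 9. Acyl transfer at the doubly ortho-substituted carbonyl may be sluggish, so that base-induced β-elimination of the aroyloxy group from the product, or participation by the dithiane sulfur, competes. The fallback sets out from 4 and 19 and returns at 21. Alcohol 4 is taken through the three-component carbonylation of step 2 with (S)-propylene oxide in place of 2, to give (R)-1-[3,5-bis(benzyloxy)phenyl]propan-2-yl (S)-3-hydroxybutanoate F5. Mitsunobu esterification of acid 19 with F5 (PPh3, DIAD, toluene, 0 °C to rt) then forms the same ester bond by SN2 displacement at the carbinol carbon with inversion. The carboxylate acts as the nucleophile, so crowding at the carboxyl carbon no longer matters.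

3. Step 10. S-Methylation of the fully substituted, neopentyl-like dithiane may be slow, and forcing it may cause β-elimination of the benzyloxy group from the freed ketone or enol lactonisation onto the neighbouring ester. The fallback sets out from 17 and returns at 22, exchanging the mask early on a simpler compound.
   - Hg(ClO4)2 and CaCO3 in THF/H2O at 0 °C hydrolyse 17 to (R)-4-(benzyloxy)-1-[3,5-bis(benzyloxy)-2-bromophenyl]pentan-2-one F6.
   - Ketalisation with 1,2-bis(trimethylsilyloxy)ethane and catalytic Me3SiOTf in CH2Cl2 at −78 °C gives 2-{[3,5-bis(benzyloxy)-2-bromophenyl]methyl}-2-[(R)-2-(benzyloxy)propyl]-1,3-dioxolane F7.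
   - n-BuLi at −78 °C gives the corresponding aryllithium F8, and CO2 with a buffered work-up gives 2,4-bis(benzyloxy)-6-({2-[(R)-2-(benzyloxy)propyl]-1,3-dioxolan-2-yl}methyl)benzoic acid F9.
   - The chloroenamine of step 9 gives the acid chloride F10, which acylates 8 (Et3N, DMAP) to the dioxolane triester F11.
   - PPTS in wet acetone at rt then removes the dioxolane to give 22.

**Further compounds**

F1 | step 2 | methyl (R)-3-hydroxybutanoate | C[C@@H](O)CC(=O)OC
F2 | step 2 | methyl (R)-3-[(tert-butyldimethylsilyl)oxy]butanoate | C[C@@H](O[Si](C)(C)C(C)(C)C)CC(=O)OC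
F3 | step 2 | (R)-3-[(tert-butyldimethylsilyl)oxy]butanoic acid | C[C@@H](O[Si](C)(C)C(C)(C)C)CC(=O)O
F4 | step 2 | (R)-1-[3,5-bis(benzyloxy)phenyl]propan-2-yl (R)-3-[(tert-butyldimethylsilyl)oxy]butanoate | C[C@H](Cc1cc(OCc2ccccc2)cc(OCc2ccccc2)c1)OC(=O)C[C@@H](C)O[Si](C)(C)C(C)(C)C
F5 | step 9 | (R)-1-[3,5-bis(benzyloxy)phenyl]propan-2-yl (S)-3-hydroxybutanoate | C[C@H](Cc1cc(OCc2ccccc2)cc(OCc2ccccc2)c1)OC(=O)C[C@H](C)O
F6 | step 10 | (R)-4-(benzyloxy)-1-[3,5-bis(benzyloxy)-2-bromophenyl]pentan-2-one | C[C@@H](OCc1ccccc1)CC(=O)Cc1cc(OCc2ccccc2)cc(OCc2ccccc2)c1Br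
F7 | step 10 | 2-{[3,5-bis(benzyloxy)-2-bromophenyl]methyl}-2-[(R)-2-(benzyloxy)propyl]-1,3-dioxolane | C[C@@H](OCc1ccccc1)CC1(Cc2cc(OCc3ccccc3)cc(OCc3ccccc3)c2Br)OCCO1
F8 | step 10 | {2,4-bis(benzyloxy)-6-({2-[(R)-2-(benzyloxy)propyl]-1,3-dioxolan-2-yl}methyl)phenyl}lithium | C[C@@H](OCc1ccccc1)CC1(Cc2cc(OCc3ccccc3)cc(OCc3ccccc3)c2[Li])OCCO1
F9 | step 10 | 2,4-bis(benzyloxy)-6-({2-[(R)-2-(benzyloxy)propyl]-1,3-dioxolan-2-yl}methyl)benzoic acid | C[C@@H](OCc1ccccc1)CC1(Cc2cc(OCc3ccccc3)cc(OCc3ccccc3)c2C(=O)O)OCCO1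
F10 | step 10 | 2,4-bis(benzyloxy)-6-({2-[(R)-2-(benzyloxy)propyl]-1,3-dioxolan-2-yl}methyl)benzoyl chloride | C[C@@H](OCc1ccccc1)CC1(Cc2cc(OCc3ccccc3)cc(OCc3ccccc3)c2C(Cl)=O)OCCO1
F11 | step 10 | (R)-4-{[(R)-1-[3,5-bis(benzyloxy)phenyl]propan-2-yl]oxy}-4-oxobutan-2-yl 2,4-bis(benzyloxy)-6-({2-[(R)-2-(benzyloxy)propyl]-1,3-dioxolan-2-yl}methyl)benzoate | C[C@H](Cc1cc(OCc2ccccc2)cc(OCc2ccccc2)c1)OC(=O)C[C@@H](C)OC(=O)c1c(OCc2ccccc2)cc(OCc2ccccc2)cc1CC1(C[C@@H](C)OCc2ccccc2)OCCO1
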